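**Retrosynthetic overview**
- Artelasticin comes from its tetra-MOM ether by a final global acetal cleavage.
- Key disconnection C2–C1': the chromone C2, normally the electrophilic carbon, is used as a nucleophile (a C2-zincated chromone, i.e. a β-acylvinyl anion and masked acyl anion) and joined to ring B as an electrophilic aryl bromide (Negishi).
- The 3,6,8-triprenylchromone comes from an o-hydroxyaryl homoprenyl ketone plus a one-carbon amide acetal (ring C closure); the C3 prenyl comes from enolate alkylation of the methyl ketone.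
- The ring A prenyl groups come from twofold C-prenylation of phloroacetophenone.
- Ring order: rings A and B are bought as benzenes; ring C is the only ring made, and it is closed before ring B is attached.

Assumption: artelasticin has no stereocentre and no stereogenic double bond, so "single enantiomer" is read as the one achiral structure given and no stereocontrol is needed.
Assumption: where identical MOM groups go on or come off within one step (steps 2, 5, 7), the order written for the non-isolated intermediates is the most likely one; any other order gives the same product.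

**Route**

Step 1
Reactants: 1 2',4',6'-trihydroxyacetophenone; 2 prenyl bromide (1-bromo-3-methylbut-2-ene)
Product: 4 1-[2,4,6-trihydroxy-3,5-bis(3-methylbut-2-enyl)phenyl]ethanone, via mono-C-prenyl ketone 3 (not isolated)
Conditions: 2 (2.2 equiv), KOH (10% aq), 0 °C to rt
Reagents that add atoms: none
Why: Twofold C-alkylation of the ambident phloroglucinol-type phenolate (Friedel–Crafts-type C-prenylation in water, where hydrogen bonding to oxygen steers the allylic bromide to the two equivalent ring carbons) gives the symmetric diprenyl ketone in the modest yield usual for this cheap first step, with no stereocentre formed.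

Step 2
Reactants: 4 1-[2,4,6-trihydroxy-3,5-bis(3-methylbut-2-enyl)phenyl]ethanone
Product: 6 1-[2-hydroxy-4,6-bis(methoxymethoxy)-3,5-bis(3-methylbut-2-enyl)phenyl]ethanone, via 4-O-MOM ether 5 (not isolated)
Conditions: MOMCl (2.3 equiv), i-Pr2NEt, CH2Cl2, 0 °C to rt
Reagents that add atoms: chloromethyl methyl ether (MOMCl), COCCl
Why: Williamson-type O-alkylation (MOM protection) takes the para hydroxyl and one ortho hydroxyl, while the last hydroxyl is held in a strong hydrogen bond to the ketone and stays free for the later closure of ring C.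

Step 3
Reactants: 6 1-[2-hydroxy-4,6-bis(methoxymethoxy)-3,5-bis(3-methylbut-2-enyl)phenyl]ethanone; 2 prenyl bromide
Product: 8 1-[2-hydroxy-4,6-bis(methoxymethoxy)-3,5-bis(3-methylbut-2-enyl)phenyl]-5-methylhex-4-en-1-one, via dilithium enolate-phenoxide 7 (not isolated)
Conditions: LiN(i-Pr)2 (2.2 equiv), THF, −78 °C; then 2 (1.05 equiv), −78 to 0 °C; H2O quench
Reagents that add atoms: none
Why: SN2 alkylation of the kinetic lithium enolate (a dianion with the unreactive chelated lithium phenoxide) by the allylic bromide gives the homoprenyl ketone whose α-carbon is the future C3 carrying its prenyl group.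

Step 4
Reactants: 8 1-[2-hydroxy-4,6-bis(methoxymethoxy)-3,5-bis(3-methylbut-2-enyl)phenyl]-5-methylhex-4-en-1-one
Product: 10 5,7-bis(methoxymethoxy)-3,6,8-tris(3-methylbut-2-enyl)-4H-chromen-4-one, via enaminone 9 (not isolated)
Conditions: Me2NCH(OMe)2 (5 equiv), toluene, 110 °C; then AcOH (cat.), 80 °C
Reagents that add atoms: N,N-dimethylformamide dimethyl acetal, COC(OC)N(C)C
Why: Aminomethylenation of the ketone α-CH2 gives a push–pull enaminone that closes ring C by intramolecular oxa-Michael addition and loss of dimethylamine (enaminone chromone synthesis), leaving C2–H as the only sp2 C–H of the bicycle.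

Step 5
Reactants: 11 4-bromoresorcinol (4-bromobenzene-1,3-diol)
Product: 13 1-bromo-2,4-bis(methoxymethoxy)benzene, via mono-MOM bromophenol 12 (not isolated)
Conditions: MOMCl (2.5 equiv), i-Pr2NEt, CH2Cl2, 0 °C to rt
Reagents that add atoms: chloromethyl methyl ether (MOMCl), COCCl
Why: Standard MOM protection (Williamson-type O-alkylation) of both phenols removes the acidic protons so that the aryl bromide tolerates the organozinc partner.

Step 6
Reactants: 10 5,7-bis(methoxymethoxy)-3,6,8-tris(3-methylbut-2-enyl)-4H-chromen-4-one; 13 1-bromo-2,4-bis(methoxymethoxy)benzene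
Product: 15 2-[2,4-bis(methoxymethoxy)phenyl]-5,7-bis(methoxymethoxy)-3,6,8-tris(3-methylbut-2-enyl)-4H-chromen-4-one, via C2 chromonylzinc chloride 14 (not isolated)
Conditions: (TMP)ZnCl·LiCl (1.3 equiv; TMP = 2,2,6,6-tetramethylpiperidid-1-yl), MgCl2 (1.3 equiv), THF, 25 °C; then 13 (1.2 equiv), Pd(OAc)2 (3 mol%), SPhos (6 mol%), 50 °C
Reagents that add atoms: none
Why: C2–H is acidified by the ring oxygen and by Lewis-acid complexation of the pyrone carbonyl, so directed zincation gives a C2 alkenylzinc (a β-acylvinyl anion and masked acyl anion, reversed polarity at the normally electrophilic C2) that is joined to the electrophilic aryl bromide by Negishi cross-coupling.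

Step 7
Reactants: 15 2-[2,4-bis(methoxymethoxy)phenyl]-5,7-bis(methoxymethoxy)-3,6,8-tris(3-methylbut-2-enyl)-4H-chromen-4-one
Product: 19 artelasticin 2-(2,4-dihydroxyphenyl)-5,7-dihydroxy-3,6,8-tris(3-methylbut-2-enyl)-4H-chromen-4-one, via 5-hydroxy tris-MOM flavone 16 (not isolated), via 5,7-dihydroxy bis-MOM flavone 17 (not isolated), via 4'-O-MOM flavone 18 (not isolated)
Conditions: HCl (1.25 M in MeOH, cat.), MeOH–THF 3:1, 25 to 40 °C, stopped at full conversion
Reagents that add atoms: none
Why: Acid-catalysed transacetalisation of the four aryl MOM acetals to methanol frees the phenols under mild, short exposure that the trisubstituted prenyl alkenes tolerate, and the achiral product has no stereocentre to set.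

**Compound list**

1 | 2',4',6'-trihydroxyacetophenone | CC(=O)c1c(O)cc(O)cc1O | starting material
2 | prenyl bromide (1-bromo-3-methylbut-2-ene) | CC(C)=CCBr | starting material
3 | 1-[2,4,6-trihydroxy-3-(3-methylbut-2-enyl)phenyl]ethanone | CC(=O)c1c(O)cc(O)c(CC=C(C)C)c1O | intermediate (not isolated)
4 | 1-[2,4,6-trihydroxy-3,5-bis(3-methylbut-2-enyl)phenyl]ethanone | CC(=O)c1c(O)c(CC=C(C)C)c(O)c(CC=C(C)C)c1O | intermediate
5 | 1-[2,6-dihydroxy-4-(methoxymethoxy)-3,5-bis(3-methylbut-2-enyl)phenyl]ethanone | CC(=O)c1c(O)c(CC=C(C)C)c(OCOC)c(CC=C(C)C)c1O | intermediate (not isolated)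
6 | 1-[2-hydroxy-4,6-bis(methoxymethoxy)-3,5-bis(3-methylbut-2-enyl)phenyl]ethanone | CC(=O)c1c(O)c(CC=C(C)C)c(OCOC)c(CC=C(C)C)c1OCOC | intermediate
7 | dilithium enolate-phenoxide of 6 | [Li+].[Li+].C=C([O-])c1c([O-])c(CC=C(C)C)c(OCOC)c(CC=C(C)C)c1OCOC | intermediate (not isolated)
8 | 1-[2-hydroxy-4,6-bis(methoxymethoxy)-3,5-bis(3-methylbut-2-enyl)phenyl]-5-methylhex-4-en-1-one | CC(C)=CCCC(=O)c1c(O)c(CC=C(C)C)c(OCOC)c(CC=C(C)C)c1OCOC | intermediate
9 | 2-[(dimethylamino)methylidene]-1-[2-hydroxy-4,6-bis(methoxymethoxy)-3,5-bis(3-methylbut-2-enyl)phenyl]-5-methylhex-4-en-1-one (interconverting E/Z mixture, geometry lost on cyclisation) | CN(C)C=C(CC=C(C)C)C(=O)c1c(O)c(CC=C(C)C)c(OCOC)c(CC=C(C)C)c1OCOC | intermediate (not isolated)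
10 | 5,7-bis(methoxymethoxy)-3,6,8-tris(3-methylbut-2-enyl)-4H-chromen-4-one | O=c1c(CC=C(C)C)coc2c(CC=C(C)C)c(OCOC)c(CC=C(C)C)c(OCOC)c12 | intermediate
11 | 4-bromoresorcinol (4-bromobenzene-1,3-diol) | Oc1ccc(Br)c(O)c1 | starting material
12 | 2-bromo-5-(methoxymethoxy)phenol | COCOc1ccc(Br)c(O)c1 | intermediate (not isolated)
13 | 1-bromo-2,4-bis(methoxymethoxy)benzene | COCOc1ccc(Br)c(OCOC)c1 | intermediate
14 | chloro[5,7-bis(methoxymethoxy)-3,6,8-tris(3-methylbut-2-enyl)-4-oxo-4H-chromen-2-yl]zinc | Cl[Zn]c1oc2c(CC=C(C)C)c(OCOC)c(CC=C(C)C)c(OCOC)c2c(=O)c1CC=C(C)C | intermediate (not isolated)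
15 | 2-[2,4-bis(methoxymethoxy)phenyl]-5,7-bis(methoxymethoxy)-3,6,8-tris(3-methylbut-2-enyl)-4H-chromen-4-one | COCOc1ccc(-c2oc3c(CC=C(C)C)c(OCOC)c(CC=C(C)C)c(OCOC)c3c(=O)c2CC=C(C)C)c(OCOC)c1 | intermediate
16 | 2-[2,4-bis(methoxymethoxy)phenyl]-5-hydroxy-7-(methoxymethoxy)-3,6,8-tris(3-methylbut-2-enyl)-4H-chromen-4-one | COCOc1ccc(-c2oc3c(CC=C(C)C)c(OCOC)c(CC=C(C)C)c(O)c3c(=O)c2CC=C(C)C)c(OCOC)c1 | intermediate (not isolated)
17 | 2-[2,4-bis(methoxymethoxy)phenyl]-5,7-dihydroxy-3,6,8-tris(3-methylbut-2-enyl)-4H-chromen-4-one | COCOc1ccc(-c2oc3c(CC=C(C)C)c(O)c(CC=C(C)C)c(O)c3c(=O)c2CC=C(C)C)c(OCOC)c1 | intermediate (not isolated)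
18 | 5,7-dihydroxy-2-[2-hydroxy-4-(methoxymethoxy)phenyl]-3,6,8-tris(3-methylbut-2-enyl)-4H-chromen-4-one | COCOc1ccc(-c2oc3c(CC=C(C)C)c(O)c(CC=C(C)C)c(O)c3c(=O)c2CC=C(C)C)c(O)c1 | intermediate (not isolated)
19 | artelasticin, 2-(2,4-dihydroxyphenyl)-5,7-dihydroxy-3,6,8-tris(3-methylbut-2-enyl)-4H-chromen-4-one (achiral) | CC(C)=CCc1c(O)c(CC=C(C)C)c2oc(-c3ccc(O)cc3O)c(CC=C(C)C)c(=O)c2c1O | target

**Totals**
Total step count: 7. Longest linear sequence: 6 (steps 1, 2, 3, 4, 6, 7); step 5 is the one-step side branch for ring B.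

**Three steps most likely to fail, with fallbacks**

Step 6 is the main risk. The chromone is electron-rich and fully substituted, so zincation may be slow, and the coupling builds a crowded C2–aryl bond next to the C3 prenyl group and an ortho MOM ether. The fallback keeps C2 as the nucleophile but uses an isolable reagent and a different coupling. It sets out from 10. Deprotonation with the stronger amide Li(TMP) in THF at −78 °C and trapping with Bu3SnCl gives the purifiable stannane 5,7-bis(methoxymethoxy)-3,6,8-tris(3-methylbut-2-enyl)-2-(tributylstannyl)-4H-chromen-4-one F1. A fluoride- and copper-promoted Stille coupling of this with 13 (Pd(P(t-Bu)3)2, CuI, CsF, dioxane, 80 °C) comes back to the route at 15.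

Step 7 is the second risk. Protic acid can add a phenol across a neighbouring prenyl double bond (chroman formation at the 5-OH/6-prenyl, 7-OH/6- or 8-prenyl and 2'-OH/3-prenyl pairs). The fallback avoids protic acid and sets out from 15. TMSOTf with 2,2'-bipyridyl in MeCN at 0 °C exchanges each aryl MOM acetal for a silyl ether under buffered, non-protic conditions. This gives 3,6,8-tris(3-methylbut-2-enyl)-5,7-bis(trimethylsilyloxy)-2-[2,4-bis(trimethylsilyloxy)phenyl]-4H-chromen-4-one F2. Brief treatment with water cleaves the Si–O bonds and comes back to the route at 19.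

Step 4 is the third risk. The amide acetal may react slowly at the hindered α-CH2, or may O-methylate the one free phenol that is needed for ring closure. The fallback closes ring C by a Claisen formylation instead and sets out from 8. NaH (3 equiv) and HCO2Et in THF (0 °C to rt) formylate the ketone enolate irreversibly. Acidification with AcOH gives the cyclic hemiacetal 2-hydroxy-5,7-bis(methoxymethoxy)-3,6,8-tris(3-methylbut-2-enyl)chroman-4-one F3 (mixture of diastereomers, both stereocentres lost in the next operation). Dehydration with catalytic PPTS in toluene at 70 °C comes back to the route at 10.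

**Further compounds**
F1 | step 6 | 5,7-bis(methoxymethoxy)-3,6,8-tris(3-methylbut-2-enyl)-2-(tributylstannyl)-4H-chromen-4-one | CCCC[Sn](CCCC)(CCCC)c1oc2c(CC=C(C)C)c(OCOC)c(CC=C(C)C)c(OCOC)c2c(=O)c1CC=C(C)C
F2 | step 7 | 3,6,8-tris(3-methylbut-2-enyl)-5,7-bis(trimethylsilyloxy)-2-[2,4-bis(trimethylsilyloxy)phenyl]-4H-chromen-4-one | C[Si](C)(C)Oc1ccc(-c2oc3c(CC=C(C)C)c(O[Si](C)(C)C)c(CC=C(C)C)c(O[Si](C)(C)C)c3c(=O)c2CC=C(C)C)c(O[Si](C)(C)C)c1
F3 | step 4 | 2-hydroxy-5,7-bis(methoxymethoxy)-3,6,8-tris(3-methylbut-2-enyl)chroman-4-one (mixture of diastereomers, stereocentres undefined) | O=C1C(CC=C(C)C)C(O)Oc2c(CC=C(C)C)c(OCOC)c(CC=C(C)C)c(OCOC)c12
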